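## Retrosynthetic overview

1. The strategy rests on the oxane ring (O1, C2 aryl, C3, C4 OH, C5, C6 arylethyl; Ca is the styryl-bearing carbon on C3): its axial C4 hydroxyl is trans to the equatorial C6 chain and cis to the equatorial C3 branch, a pattern that a metal-bridged lactone aldol can relay from C6 alone.
2. C2 is disconnected last: aryllithium addition to a δ-lactone and silane reduction of the lactol set C2, leading back to 4-hydroxy lactone 26.
3. The C3–C4 bond and the only ring closure come from a SmI2 Reformatsky lactonisation of α-bromo ester aldehyde 25, which sets C3 and C4.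
4. 25 is assembled from the ester bond O1–C2 (phosphonoacetate of the C4–C6 diol fragment), a Horner–Wadsworth–Emmons olefination, a rhodium-catalysed styryl conjugate addition (Ca) and an enolate bromination.
5. C6 and the side-chain carbinol both come from one Noyori hydrogenation product (7). Ring order: lactone (step 17), then oxane by reduction at C2 (step 20).

Key step: step 17

Abbreviations: TBS = tert-butyldimethylsilyl, TES = triethylsilyl, Ar = 4-(TBSO)phenyl.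

Remark: the descriptor at Ca (3R in 21, 3S from 23 on) and at ring C3 (S in 26–30, R in 31, S in 32) changes only because substituent priorities change; no configuration is inverted at these centres.

## Route

Step 1
Reactants: 1 3-(4-hydroxyphenyl)propanoic acid
Product: 3 3-[4-(TBSO)phenyl]propanoic acid, via bis-silylated ester 2 (not isolated)
Conditions: TBSCl (2.3 equiv), imidazole, DMF, rt; then AcOH/THF/H2O, rt
Reagents that add atoms: tert-butyldimethylsilyl chloride, CC(C)(C)[Si](C)(C)Cl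
Why: Silyl ether protection of the phenol, in which the co-formed silyl ester is far more labile and should be hydrolysed selectively by dilute acetic acid.

Step 2
Reactants: 3 3-[4-(TBSO)phenyl]propanoic acid; 4 Meldrum's acid
Product: 6 methyl 3-oxo-5-[4-(TBSO)phenyl]pentanoate, via acyl Meldrum's acid 5 (not isolated)
Conditions: DCC, DMAP, CH2Cl2, 0 °C → rt; filter; then MeOH, reflux
Reagents that add atoms: methanol, CO
Why: Carbodiimide C-acylation of Meldrum's acid followed by methanolysis with loss of acetone and CO2 is the standard Meldrum's acid synthesis of β-keto esters and leaves the aryl silyl ether alone.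

Step 3
Reactants: 6 methyl 3-oxo-5-[4-(TBSO)phenyl]pentanoate
Product: 7 methyl (3S)-3-hydroxy-5-[4-(TBSO)phenyl]pentanoate
Conditions: H2 (20 bar), [RuCl(p-cymene)((S)-BINAP)]Cl (0.5 mol%), MeOH, 60 °C
Reagents that add atoms: none
Why: Noyori asymmetric hydrogenation of a chelating β-keto ester, in which (S)-BINAP should give the 3S alcohol (the sense known for 3-oxoalkanoates), setting the centre that becomes both C6 and the side-chain carbinol.

Step 4
Reactants: 7 methyl (3S)-3-hydroxy-5-[4-(TBSO)phenyl]pentanoate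
Product: 8 (3S)-5-[4-(TBSO)phenyl]pentane-1,3-diol
Conditions: LiBH4, THF, 0 °C → rt
Reagents that add atoms: none
Why: Borohydride reduction of a β-hydroxy ester to the 1,3-diol, mild enough to spare the aryl silyl ether and not touching the carbinol centre.

Step 5
Reactants: 8 (3S)-5-[4-(TBSO)phenyl]pentane-1,3-diol
Product: 9 (3S)-5-[4-(TBSO)phenyl]-1-(TESO)pentan-3-ol
Conditions: Et3SiCl (1.05 equiv), imidazole, CH2Cl2, −78 → −40 °C
Reagents that add atoms: triethylsilyl chloride, CC[Si](Cl)(CC)CC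
Why: Selective silylation of the less hindered primary hydroxyl of a 1,3-diol at low temperature, leaving the secondary C6 hydroxyl free for acylation.

Step 6
Reactants: 9 (3S)-5-[4-(TBSO)phenyl]-1-(TESO)pentan-3-ol; 10 2-(diethoxyphosphoryl)acetic acid
Product: 11 (3S)-5-[4-(TBSO)phenyl]-1-(TESO)pentan-3-yl 2-(diethoxyphosphoryl)acetate
Conditions: DCC, DMAP (cat.), CH2Cl2, 0 °C → rt
Reagents that add atoms: none
Why: Steglich esterification, which forms the O1–C2 ester bond with retention at C6 and brings in C2 and C3 as a phosphonoacetate.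

Step 7
Reactants: 7 methyl (3S)-3-hydroxy-5-[4-(TBSO)phenyl]pentanoate
Product: 12 methyl (3S)-3-(TBSO)-5-[4-(TBSO)phenyl]pentanoate
Conditions: TBSCl, imidazole, DMF, rt
Reagents that add atoms: tert-butyldimethylsilyl chloride, CC(C)(C)[Si](C)(C)Cl
Why: Standard silyl ether protection of the secondary alcohol that becomes the side-chain carbinol.

Step 8
Reactants: 12 methyl (3S)-3-(TBSO)-5-[4-(TBSO)phenyl]pentanoate
Product: 13 (3S)-3-(TBSO)-5-[4-(TBSO)phenyl]pentanal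
Conditions: i-Bu2AlH (1.1 equiv), CH2Cl2, −78 °C; aq. potassium sodium tartrate
Reagents that add atoms: none
Why: Partial reduction of a methyl ester with i-Bu2AlH at −78 °C, where the tetrahedral aluminium hemiacetal of a β-silyloxy ester should survive until work-up and release the aldehyde.

Step 9
Reactants: 11 (3S)-5-[4-(TBSO)phenyl]-1-(TESO)pentan-3-yl 2-(diethoxyphosphoryl)acetate; 13 (3S)-3-(TBSO)-5-[4-(TBSO)phenyl]pentanal
Product: 14 (3S)-5-Ar-1-(TESO)pentan-3-yl (2E,5S)-5-(TBSO)-7-Ar-hept-2-enoate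
Conditions: LiCl, i-Pr2NEt, MeCN, rt
Reagents that add atoms: none
Why: Horner–Wadsworth–Emmons olefination under Masamune–Roush conditions, E-selective and mild enough to avoid β-elimination of the silyloxy aldehyde.

Step 10
Reactants: 15 4-acetoxystyrene
Product: 17 tert-butyl(4-ethenylphenoxy)dimethylsilane, via 4-ethenylphenol 16 (not isolated)
Conditions: K2CO3 (0.2 equiv), MeOH, 0 °C; neutral work-up; then TBSCl, imidazole, DMF, rt
Reagents that add atoms: tert-butyldimethylsilyl chloride, CC(C)(C)[Si](C)(C)Cl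
Why: Base-catalysed methanolysis of the aryl acetate followed directly by silylation swaps the protecting group without storing the polymerisation-prone vinylphenol.

Step 11
Reactants: 17 tert-butyl(4-ethenylphenoxy)dimethylsilane; 18 2-ethenyl-4,4,5,5-tetramethyl-1,3,2-dioxaborolane
Product: 19 (E)-2-{2-[4-(TBSO)phenyl]ethenyl}-4,4,5,5-tetramethyl-1,3,2-dioxaborolane
Conditions: second-generation Grubbs catalyst (3 mol%), CH2Cl2, 40 °C
Reagents that add atoms: none
Why: Olefin cross-metathesis of a styrene with a vinylboronate, driven by loss of ethene and expected to give the E-alkenylboronate.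

Step 12
Reactants: 19 (E)-2-{2-[4-(TBSO)phenyl]ethenyl}-4,4,5,5-tetramethyl-1,3,2-dioxaborolane
Product: 20 (E)-2-[4-(TBSO)phenyl]ethenylboronic acid
Conditions: NaIO4, NH4OAc, acetone/H2O, rt
Reagents that add atoms: water, O
Why: Oxidative cleavage of the pinacol released in the boronate hydrolysis equilibrium drives it to the free boronic acid, which transmetallates to rhodium without added base.

Step 13
Reactants: 14 (3S)-5-Ar-1-(TESO)pentan-3-yl (2E,5S)-5-(TBSO)-7-Ar-hept-2-enoate; 20 (E)-2-[4-(TBSO)phenyl]ethenylboronic acid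
Product: 21 (3S)-5-Ar-1-(TESO)pentan-3-yl (3R,5S)-5-(TBSO)-7-Ar-3-[(E)-2-Ar-ethenyl]heptanoate
Conditions: 20 (3 equiv), [Rh(OH)((S)-BINAP)]2 (3 mol%), dioxane/H2O 10:1, 35 °C
Reagents that add atoms: none
Why: Rhodium-catalysed asymmetric conjugate addition of an alkenylboronic acid (Hayashi–Miyaura reaction), in which the (S)-BINAP alkenylrhodium species should insert the E-enoate on its α-si face and so set Ca as 3R under catalyst control.

Step 14
Reactants: 21 (3S)-5-Ar-1-(TESO)pentan-3-yl (3R,5S)-5-(TBSO)-7-Ar-3-[(E)-2-Ar-ethenyl]heptanoate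
Product: 23 (3S)-5-Ar-1-(TESO)pentan-3-yl (2RS,3S,5S)-2-bromo-5-(TBSO)-7-Ar-3-[(E)-2-Ar-ethenyl]heptanoate, via trimethylsilyl ketene acetal 22 (not isolated)
Conditions: LiN(i-Pr)2, Me3SiCl, THF, −78 °C; then NBS, THF, −78 °C
Reagents that add atoms: N-bromosuccinimide, O=C1CCC(=O)N1Br
Why: α-Bromination of an ester through its silyl ketene acetal, which reacts with NBS far faster than the styrene does; either epimer at the bromine-bearing carbon serves, because that centre is erased in the next carbon–carbon bond formation.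

Step 15
Reactants: 23 (3S)-5-Ar-1-(TESO)pentan-3-yl (2RS,3S,5S)-2-bromo-5-(TBSO)-7-Ar-3-[(E)-2-Ar-ethenyl]heptanoate
Product: 24 (3S)-1-hydroxy-5-Ar-pentan-3-yl (2RS,3S,5S)-2-bromo-5-(TBSO)-7-Ar-3-[(E)-2-Ar-ethenyl]heptanoate
Conditions: PPTS (cat.), MeOH/CH2Cl2 1:1, 0 °C
Reagents that add atoms: none
Why: Acid-catalysed methanolysis removes a primary TES ether selectively, since secondary alkyl and aryl TBS ethers are much slower under these conditions and no base is present to attack the bromo ester.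

Step 16
Reactants: 24 (3S)-1-hydroxy-5-Ar-pentan-3-yl (2RS,3S,5S)-2-bromo-5-(TBSO)-7-Ar-3-[(E)-2-Ar-ethenyl]heptanoate
Product: 25 (3S)-1-oxo-5-Ar-pentan-3-yl (2RS,3S,5S)-2-bromo-5-(TBSO)-7-Ar-3-[(E)-2-Ar-ethenyl]heptanoate
Conditions: Dess–Martin periodinane, NaHCO3, CH2Cl2, 0 °C → rt; used at once
Reagents that add atoms: none
Why: Dess–Martin oxidation gives the β-acyloxy aldehyde under near-neutral conditions that should avoid β-elimination of the carboxylate.

Step 17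
Reactants: 25 (3S)-1-oxo-5-Ar-pentan-3-yl (2RS,3S,5S)-2-bromo-5-(TBSO)-7-Ar-3-[(E)-2-Ar-ethenyl]heptanoate
Product: 26 (3S,4S,6S)-4-hydroxy-6-(2-Ar-ethyl)-3-[(1E,3S,5S)-5-(TBSO)-1,7-di-Ar-hept-1-en-3-yl]oxan-2-one
Conditions: SmI2 (2.5 equiv, 0.1 M in THF), slow addition of 25, THF, −78 °C; pH 7 buffer at −78 °C
Reagents that add atoms: none
Why: Two single-electron transfers from divalent samarium cleave the C3–Br bond and give an O-bound enolate of trivalent samarium, which adds to the tethered C4 aldehyde to form the C3–C4 bond and the lactone ring (O1, C2, C3, C4, C5, C6); the closest known reaction type is the SmI2-promoted intramolecular Reformatsky cyclisation of β-(α-bromoacyloxy) aldehydes to β-hydroxy δ-lactones. The ring closes in the 6-(enolendo)-exo-trig mode, since both enolate carbons (C2 and C3) lie in the new ring and the aldehyde oxygen stays outside it. C4 is set by the samarium bridge between the enolate oxygen and the aldehyde oxygen in a chair-like lactone transition state with the C6 arylethyl chain equatorial, which forces the C4 oxygen axial and therefore trans to the C6 chain. C3 is set by enolate geometry: the enolate with the Ca branch cis to the samarium-bound oxygen should be the one that cyclises, because the other geometry pushes the branch against the O1–C6 bond in the s-cis ester arrangement that an enolendo closure needs, and it delivers the branch equatorial and cis to the C4 hydroxyl. The step needs chemoselective reduction of the α-bromo ester beside the aldehyde and the styrene, which the much easier reduction of the carbon–bromine bond by SmI2 in THF at −78 °C without additives should secure, and it needs no control at the bromine-bearing carbon because that centre becomes planar in the enolate.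

Step 18
Reactants: 26 (3S,4S,6S)-4-hydroxy-6-(2-Ar-ethyl)-3-[(1E,3S,5S)-5-(TBSO)-1,7-di-Ar-hept-1-en-3-yl]oxan-2-one
Product: 27 (3S,4S,6S)-4-(TBSO)-6-(2-Ar-ethyl)-3-[(1E,3S,5S)-5-(TBSO)-1,7-di-Ar-hept-1-en-3-yl]oxan-2-one
Conditions: TBSOTf, 2,6-lutidine, CH2Cl2, −78 → 0 °C
Reagents that add atoms: tert-butyldimethylsilyl trifluoromethanesulfonate, CC(C)(C)[Si](C)(C)OS(=O)(=O)C(F)(F)F
Why: Silylation of the hindered axial C4 hydroxyl with the silyl triflate and a non-nucleophilic base, which removes the acidic proton and the retro-aldol pathway before the organolithium step without epimerising C3.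

Step 19
Reactants: 27 (3S,4S,6S)-4-(TBSO)-6-(2-Ar-ethyl)-3-[(1E,3S,5S)-5-(TBSO)-1,7-di-Ar-hept-1-en-3-yl]oxan-2-one; 28 (4-bromophenoxy)(tert-butyl)dimethylsilane
Product: 30 (3S,4S,6S)-2-Ar-4-(TBSO)-6-(2-Ar-ethyl)-3-[(1E,3S,5S)-5-(TBSO)-1,7-di-Ar-hept-1-en-3-yl]oxan-2-ol (lactol; either C2 epimer), via aryllithium 29 (not isolated)
Conditions: 28, n-BuLi, THF, −78 °C; then 27, THF, −78 °C; AcOH quench at −78 °C
Reagents that add atoms: none
Why: Bromine–lithium exchange and 1,2-addition of the aryllithium to the lactone (the lactone route to C-aryl glycosides), in which the tetrahedral lithium hemiketal is stable at −78 °C and so should prevent a second addition.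

Step 20
Reactants: 30 (3S,4S,6S)-2-Ar-4-(TBSO)-6-(2-Ar-ethyl)-3-[(1E,3S,5S)-5-(TBSO)-1,7-di-Ar-hept-1-en-3-yl]oxan-2-ol
Product: 31 (2S,3R,4S,6S)-2-Ar-4-(TBSO)-6-(2-Ar-ethyl)-3-[(1E,3S,5S)-5-(TBSO)-1,7-di-Ar-hept-1-en-3-yl]oxane
Conditions: Et3SiH (5 equiv), BF3·OEt2 (2 equiv), CH2Cl2, −78 → −40 °C
Reagents that add atoms: none
Why: Ionic reduction of the lactol through its aryl-stabilised oxocarbenium ion, where hydride should add along the axial trajectory of the half-chair with the C6 chain and C3 branch pseudo-equatorial, placing H axial and the aryl group equatorial at C2 (2,6-cis, 2,3-trans).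

Step 21
Reactants: 31 (2S,3R,4S,6S)-2-Ar-4-(TBSO)-6-(2-Ar-ethyl)-3-[(1E,3S,5S)-5-(TBSO)-1,7-di-Ar-hept-1-en-3-yl]oxane
Product: 32 blepharocalyxin C
Conditions: Bu4NF (excess), AcOH, THF, 0 °C → rt, under argon
Reagents that add atoms: none
Why: Fluoride desilylation of the three aryl and two alkyl TBS ethers, buffered with acetic acid so that no free phenoxide can open the benzylic C2–O1 bond or oxidise in air.

## Compound list

1 | 3-(4-hydroxyphenyl)propanoic acid | OC(=O)CCc1ccc(O)cc1 | starting material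
2 | TBS 3-[4-(TBSO)phenyl]propanoate | CC(C)(C)[Si](C)(C)OC(=O)CCc1ccc(O[Si](C)(C)C(C)(C)C)cc1 | intermediate
3 | 3-[4-(TBSO)phenyl]propanoic acid | OC(=O)CCc1ccc(O[Si](C)(C)C(C)(C)C)cc1 | intermediate
4 | Meldrum's acid (2,2-dimethyl-1,3-dioxane-4,6-dione) | CC1(C)OC(=O)CC(=O)O1 | starting material
5 | 5-{3-[4-(TBSO)phenyl]propanoyl}-2,2-dimethyl-1,3-dioxane-4,6-dione | CC1(C)OC(=O)C(C(=O)CCc2ccc(O[Si](C)(C)C(C)(C)C)cc2)C(=O)O1 | intermediate
6 | methyl 3-oxo-5-[4-(TBSO)phenyl]pentanoate | COC(=O)CC(=O)CCc1ccc(O[Si](C)(C)C(C)(C)C)cc1 | intermediate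
7 | methyl (3S)-3-hydroxy-5-[4-(TBSO)phenyl]pentanoate | COC(=O)C[C@@H](O)CCc1ccc(O[Si](C)(C)C(C)(C)C)cc1 | intermediate
8 | (3S)-5-[4-(TBSO)phenyl]pentane-1,3-diol | OCC[C@@H](O)CCc1ccc(O[Si](C)(C)C(C)(C)C)cc1 | intermediate
9 | (3S)-5-[4-(TBSO)phenyl]-1-(TESO)pentan-3-ol | CC[Si](CC)(CC)OCC[C@@H](O)CCc1ccc(O[Si](C)(C)C(C)(C)C)cc1 | intermediate
10 | 2-(diethoxyphosphoryl)acetic acid | CCOP(=O)(OCC)CC(=O)O | starting material
11 | (3S)-5-[4-(TBSO)phenyl]-1-(TESO)pentan-3-yl 2-(diethoxyphosphoryl)acetate | CCOP(=O)(OCC)CC(=O)O[C@@H](CCc1ccc(O[Si](C)(C)C(C)(C)C)cc1)CCO[Si](CC)(CC)CC | intermediate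
12 | methyl (3S)-3-(TBSO)-5-[4-(TBSO)phenyl]pentanoate | COC(=O)C[C@@H](O[Si](C)(C)C(C)(C)C)CCc1ccc(O[Si](C)(C)C(C)(C)C)cc1 | intermediate
13 | (3S)-3-(TBSO)-5-[4-(TBSO)phenyl]pentanal | O=CC[C@@H](O[Si](C)(C)C(C)(C)C)CCc1ccc(O[Si](C)(C)C(C)(C)C)cc1 | intermediate
14 | (3S)-5-Ar-1-(TESO)pentan-3-yl (2E,5S)-5-(TBSO)-7-Ar-hept-2-enoate | CC[Si](CC)(CC)OCC[C@H](CCc1ccc(O[Si](C)(C)C(C)(C)C)cc1)OC(=O)/C=C/C[C@@H](O[Si](C)(C)C(C)(C)C)CCc1ccc(O[Si](C)(C)C(C)(C)C)cc1 | intermediate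
15 | 4-acetoxystyrene | CC(=O)Oc1ccc(C=C)cc1 | starting material
16 | 4-ethenylphenol | Oc1ccc(C=C)cc1 | intermediate
17 | tert-butyl(4-ethenylphenoxy)dimethylsilane | CC(C)(C)[Si](C)(C)Oc1ccc(C=C)cc1 | intermediate
18 | 2-ethenyl-4,4,5,5-tetramethyl-1,3,2-dioxaborolane | C=CB1OC(C)(C)C(C)(C)O1 | starting material
19 | (E)-2-{2-[4-(TBSO)phenyl]ethenyl}-4,4,5,5-tetramethyl-1,3,2-dioxaborolane | CC(C)(C)[Si](C)(C)Oc1ccc(/C=C/B2OC(C)(C)C(C)(C)O2)cc1 | intermediate
20 | (E)-2-[4-(TBSO)phenyl]ethenylboronic acid | CC(C)(C)[Si](C)(C)Oc1ccc(/C=C/B(O)O)cc1 | intermediate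
21 | (3S)-5-Ar-1-(TESO)pentan-3-yl (3R,5S)-5-(TBSO)-7-Ar-3-[(E)-2-Ar-ethenyl]heptanoate | CC(C)(C)[Si](C)(C)Oc1ccc(/C=C/[C@H](C[C@@H](O[Si](C)(C)C(C)(C)C)CCc2ccc(O[Si](C)(C)C(C)(C)C)cc2)CC(=O)O[C@@H](CCc2ccc(O[Si](C)(C)C(C)(C)C)cc2)CCO[Si](CC)(CC)CC)cc1 | intermediate
22 | trimethylsilyl ketene acetal of 21 (either C=C geometry) | CC(C)(C)[Si](C)(C)Oc1ccc(/C=C/[C@H](C[C@@H](O[Si](C)(C)C(C)(C)C)CCc2ccc(O[Si](C)(C)C(C)(C)C)cc2)C=C(O[Si](C)(C)C)O[C@@H](CCc2ccc(O[Si](C)(C)C(C)(C)C)cc2)CCO[Si](CC)(CC)CC)cc1 | intermediate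
23 | (3S)-5-Ar-1-(TESO)pentan-3-yl (2RS,3S,5S)-2-bromo-5-(TBSO)-7-Ar-3-[(E)-2-Ar-ethenyl]heptanoate | CC(C)(C)[Si](C)(C)Oc1ccc(/C=C/[C@H](C[C@@H](O[Si](C)(C)C(C)(C)C)CCc2ccc(O[Si](C)(C)C(C)(C)C)cc2)C(Br)C(=O)O[C@@H](CCc2ccc(O[Si](C)(C)C(C)(C)C)cc2)CCO[Si](CC)(CC)CC)cc1 | intermediate
24 | (3S)-1-hydroxy-5-Ar-pentan-3-yl (2RS,3S,5S)-2-bromo-5-(TBSO)-7-Ar-3-[(E)-2-Ar-ethenyl]heptanoate | CC(C)(C)[Si](C)(C)Oc1ccc(/C=C/[C@H](C[C@@H](O[Si](C)(C)C(C)(C)C)CCc2ccc(O[Si](C)(C)C(C)(C)C)cc2)C(Br)C(=O)O[C@@H](CCc2ccc(O[Si](C)(C)C(C)(C)C)cc2)CCO)cc1 | intermediate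
25 | (3S)-1-oxo-5-Ar-pentan-3-yl (2RS,3S,5S)-2-bromo-5-(TBSO)-7-Ar-3-[(E)-2-Ar-ethenyl]heptanoate (key-step precursor) | CC(C)(C)[Si](C)(C)Oc1ccc(/C=C/[C@H](C[C@@H](O[Si](C)(C)C(C)(C)C)CCc2ccc(O[Si](C)(C)C(C)(C)C)cc2)C(Br)C(=O)O[C@@H](CCc2ccc(O[Si](C)(C)C(C)(C)C)cc2)CC=O)cc1 | intermediate
26 | (3S,4S,6S)-4-hydroxy-6-(2-Ar-ethyl)-3-[(1E,3S,5S)-5-(TBSO)-1,7-di-Ar-hept-1-en-3-yl]oxan-2-one (key-step product) | CC(C)(C)[Si](C)(C)Oc1ccc(/C=C/[C@H](C[C@@H](O[Si](C)(C)C(C)(C)C)CCc2ccc(O[Si](C)(C)C(C)(C)C)cc2)[C@@H]2C(=O)O[C@@H](CCc3ccc(O[Si](C)(C)C(C)(C)C)cc3)C[C@@H]2O)cc1 | intermediate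
27 | (3S,4S,6S)-4-(TBSO)-6-(2-Ar-ethyl)-3-[(1E,3S,5S)-5-(TBSO)-1,7-di-Ar-hept-1-en-3-yl]oxan-2-one | CC(C)(C)[Si](C)(C)Oc1ccc(/C=C/[C@H](C[C@@H](O[Si](C)(C)C(C)(C)C)CCc2ccc(O[Si](C)(C)C(C)(C)C)cc2)[C@@H]2C(=O)O[C@@H](CCc3ccc(O[Si](C)(C)C(C)(C)C)cc3)C[C@@H]2O[Si](C)(C)C(C)(C)C)cc1 | intermediate
28 | (4-bromophenoxy)(tert-butyl)dimethylsilane | CC(C)(C)[Si](C)(C)Oc1ccc(Br)cc1 | starting material
29 | [4-(TBSO)phenyl]lithium | [Li]c1ccc(O[Si](C)(C)C(C)(C)C)cc1 | intermediate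
30 | (3S,4S,6S)-2-Ar-4-(TBSO)-6-(2-Ar-ethyl)-3-[(1E,3S,5S)-5-(TBSO)-1,7-di-Ar-hept-1-en-3-yl]oxan-2-ol (lactol, either C2 epimer) | CC(C)(C)[Si](C)(C)Oc1ccc(/C=C/[C@H](C[C@@H](O[Si](C)(C)C(C)(C)C)CCc2ccc(O[Si](C)(C)C(C)(C)C)cc2)[C@@H]2C(O)(c3ccc(O[Si](C)(C)C(C)(C)C)cc3)O[C@@H](CCc3ccc(O[Si](C)(C)C(C)(C)C)cc3)C[C@@H]2O[Si](C)(C)C(C)(C)C)cc1 | intermediate
31 | (2S,3R,4S,6S)-2-Ar-4-(TBSO)-6-(2-Ar-ethyl)-3-[(1E,3S,5S)-5-(TBSO)-1,7-di-Ar-hept-1-en-3-yl]oxane (penta-TBS ether of the target) | CC(C)(C)[Si](C)(C)Oc1ccc(/C=C/[C@H](C[C@@H](O[Si](C)(C)C(C)(C)C)CCc2ccc(O[Si](C)(C)C(C)(C)C)cc2)[C@@H]2[C@@H](c3ccc(O[Si](C)(C)C(C)(C)C)cc3)O[C@@H](CCc3ccc(O[Si](C)(C)C(C)(C)C)cc3)C[C@@H]2O[Si](C)(C)C(C)(C)C)cc1 | intermediate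
32 | blepharocalyxin C, (2S,3S,4S,6S)-2-(4-hydroxyphenyl)-6-[2-(4-hydroxyphenyl)ethyl]-3-[(1E,3S,5S)-5-hydroxy-1,7-bis(4-hydroxyphenyl)hept-1-en-3-yl]oxan-4-ol | Oc1ccc(/C=C/[C@H](C[C@@H](O)CCc2ccc(O)cc2)[C@@H]2[C@@H](c3ccc(O)cc3)O[C@@H](CCc3ccc(O)cc3)C[C@@H]2O)cc1 | target

## Step count and risks

Total steps: 21. Longest linear sequence: 16 steps (1, 2, 3, 4, 5, 6, 9, 13, 14, 15, 16, 17, 18, 19, 20, 21).

**Step 17 (key step).** The samarium enolate may cyclise through the other enolate geometry or through a transition state without the samarium bridge, which would leave the Ca branch axial at C3 (poor control at C3), although C4 should still follow C6. The fallback sets out from 25 and returns at 26. Cyclisation under the same SmI2 conditions would then give the C3-epimeric hydroxy lactone F1. F1 is treated with LiN(i-Pr)2 (2.2 equiv) in THF at −78 °C to give the dilithium alkoxide–enolate F2, which cannot eliminate its oxide. Protonation of F2 at −78 °C with AcOH in THF should occur on the face anti to the C4 oxygen, the facial preference known from Fráter–Seebach reactions of β-hydroxy ester and lactone dianions. That puts the Ca branch cis to the C4 oxygen and gives 26.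

**Step 20.** Under the Lewis acid several things can go wrong: protonation and silane reduction of the electron-rich styrene, drift of C3 through the enol ether of the oxocarbenium ion, allylic ionisation of the C4 silyloxy group, or hydride delivery to the other face of C2. The fallback sets out from 30 and returns at 31. LiBH4 in THF at 0 °C reduces the open keto tautomer of 30 to the 1,5-diol F3 (both benzylic carbinol epimers). Catalytic Bi(OTf)3 or camphorsulfonic acid in CH2Cl2 at 0 °C then ionises the 4-silyloxybenzylic alcohol, and the C6 hydroxyl captures the cation (intramolecular SN1 etherification). This closure is reversible and should converge on the oxane with the C2, C3 and C6 substituents all equatorial, which is 31.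

**Step 13.** Protodeboronation of the electron-rich styrylboronic acid may outrun insertion into the hindered secondary-alkyl enoate, and catalyst control of the face may be incomplete. The fallback sets out from 13 (with 20 and 9) and returns at 21.
- Horner–Wadsworth–Emmons reaction of 13 with the known reagent (4S)-3-[2-(diethoxyphosphoryl)acetyl]-4-phenyl-1,3-oxazolidin-2-one (LiCl, i-Pr2NEt, MeCN) gives the N-enoyl imide F4.
- Iododeboronation of 20 with N-iodosuccinimide in MeCN gives, with retention, the (E)-alkenyl iodide F5.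
- Iodine–magnesium exchange on F5 with i-PrMgCl·LiCl in THF at −40 °C gives the alkenylmagnesium chloride F6.
- F6 with CuBr·SMe2 and then F4 in THF at −78 → −20 °C should add anti to the phenyl group of the chelated s-cis imide, giving the 3R adduct F7.
- LiOH/H2O2 in THF/H2O at 0 °C releases the acid F8.
- Steglich esterification of F8 with 9 (DCC, DMAP) gives 21.

## Further compounds

F1 | step 17 | (3R,4S,6S)-4-hydroxy-6-(2-Ar-ethyl)-3-[(1E,3S,5S)-5-(TBSO)-1,7-di-Ar-hept-1-en-3-yl]oxan-2-one (C3 epimer of 26) | CC(C)(C)[Si](C)(C)Oc1ccc(/C=C/[C@H](C[C@@H](O[Si](C)(C)C(C)(C)C)CCc2ccc(O[Si](C)(C)C(C)(C)C)cc2)[C@H]2C(=O)O[C@@H](CCc3ccc(O[Si](C)(C)C(C)(C)C)cc3)C[C@@H]2O)cc1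
F2 | step 17 | dilithium alkoxide–enolate of F1 (C3 planar) | CC(C)(C)[Si](C)(C)Oc1ccc(/C=C/[C@H](C[C@@H](O[Si](C)(C)C(C)(C)C)CCc2ccc(O[Si](C)(C)C(C)(C)C)cc2)C2=C(O[Li])O[C@@H](CCc3ccc(O[Si](C)(C)C(C)(C)C)cc3)C[C@@H]2O[Li])cc1
F3 | step 20 | ring-opened 1,5-diol of 30 (benzylic carbinol at former C2 as both epimers; C3, C4, C6, Ca and side-chain carbinol unchanged) | CC(C)(C)[Si](C)(C)Oc1ccc(/C=C/[C@H](C[C@@H](O[Si](C)(C)C(C)(C)C)CCc2ccc(O[Si](C)(C)C(C)(C)C)cc2)[C@H](C(O)c2ccc(O[Si](C)(C)C(C)(C)C)cc2)[C@@H](O[Si](C)(C)C(C)(C)C)C[C@@H](O)CCc2ccc(O[Si](C)(C)C(C)(C)C)cc2)cc1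
F4 | step 13 | (4S)-3-[(2E,5S)-5-(TBSO)-7-Ar-hept-2-enoyl]-4-phenyl-1,3-oxazolidin-2-one | O=C1OC[C@H](c2ccccc2)N1C(=O)/C=C/C[C@@H](O[Si](C)(C)C(C)(C)C)CCc1ccc(O[Si](C)(C)C(C)(C)C)cc1
F5 | step 13 | tert-butyl{4-[(E)-2-iodoethenyl]phenoxy}dimethylsilane | CC(C)(C)[Si](C)(C)Oc1ccc(/C=C/I)cc1
F6 | step 13 | {(E)-2-[4-(TBSO)phenyl]ethenyl}magnesium chloride | CC(C)(C)[Si](C)(C)Oc1ccc(/C=C/[Mg]Cl)cc1
F7 | step 13 | (4S)-3-{(3R,5S)-5-(TBSO)-7-Ar-3-[(E)-2-Ar-ethenyl]heptanoyl}-4-phenyl-1,3-oxazolidin-2-one | CC(C)(C)[Si](C)(C)Oc1ccc(/C=C/[C@H](C[C@@H](O[Si](C)(C)C(C)(C)C)CCc2ccc(O[Si](C)(C)C(C)(C)C)cc2)CC(=O)N2[C@@H](c3ccccc3)COC2=O)cc1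
F8 | step 13 | (3R,5S)-5-(TBSO)-7-Ar-3-[(E)-2-Ar-ethenyl]heptanoic acid | CC(C)(C)[Si](C)(C)Oc1ccc(/C=C/[C@H](C[C@@H](O[Si](C)(C)C(C)(C)C)CCc2ccc(O[Si](C)(C)C(C)(C)C)cc2)CC(=O)O)cc1
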